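**Retrosynthetic overview**
1. Target 14 is cut at the alkyne–alkene C(sp)–C(sp2) bond (Sonogashira) into the silyl-capped ethynyl oxolane ester 12 and the bromo-iodo diene 5.
2. Oxolane 12 is cut at the ring C–O bond and the exocyclic C–C bond in one operation: cobalt-catalysed oxidative cycloetherification of (S)-alkenynol 9, with the ring-closed radical captured by methyl acrylate 10. This forms the only ring, trans, from the carbinol stereocentre.
3. Alkenynol 9 comes from asymmetric transfer hydrogenation of ynone 8, made from pent-4-enoyl chloride 6 and bis(trimethylsilyl)acetylene 7.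
4. Diene 5 comes from hydrozirconation/iodination of bromoenyne 3, made by Z-selective bromomethylenation of non-8-ynal 2 from non-8-yn-1-ol 1.

Assumption: 1, 6, 7 and 10 are bought; the cobalt diketonate of step 6 is made beforehand from Co(OAc)2 and commercial 4,4,4-trifluoro-1-phenylbutane-1,3-dione and is not counted as a step.

**Route**

Step 1
Reactants: 1 non-8-yn-1-ol
Product: 2 non-8-ynal
Conditions: TEMPO (10 mol%), PhI(OAc)2 (1.1 equiv), CH2Cl2, rt
Reagents that add atoms: none
Why: Oxoammonium-catalysed (TEMPO/PhI(OAc)2) oxidation stops cleanly at the aldehyde and leaves the terminal alkyne untouched.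

Step 2
Reactants: 2 non-8-ynal
Product: 3 (Z)-1-bromodec-1-en-9-yne
Conditions: BrCH2PPh3Br (1.3 equiv), KOtBu (1.25 equiv), THF, −78 °C; then 2, −78 °C
Reagents that add atoms: (bromomethyl)triphenylphosphonium bromide, BrC[P+](c1ccccc1)(c1ccccc1)c1ccccc1.[Br-]
Why: Wittig olefination with the non-stabilised bromomethylene ylide under kinetic conditions gives the Z-bromoalkene (typically at least 10:1), and the ylide is too weak a base to deprotonate the alkyne C–H.

Step 3
Reactants: 3 (Z)-1-bromodec-1-en-9-yne
Product: 5 (1Z,9E)-1-bromo-10-iododeca-1,9-diene, via alkenylzirconocene chloride 4 (not isolated)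
Conditions: Cp2Zr(H)Cl (1.2 equiv), THF, rt, dark; then I2 (1.2 equiv), 0 °C
Reagents that add atoms: iodine, [I][I]
Why: Hydrozirconation adds Zr–H syn across the terminal alkyne with zirconium at the terminal carbon, and iodinolysis with retention gives the E-iodoalkene; the disubstituted bromoalkene reacts far more slowly.

Step 4
Reactants: 6 pent-4-enoyl chloride; 7 bis(trimethylsilyl)acetylene
Product: 8 1-(trimethylsilyl)hept-6-en-1-yn-3-one
Conditions: AlCl3 (1.1 equiv), CH2Cl2, 0 °C
Reagents that add atoms: none
Why: Friedel–Crafts-type ipso-acylation of the alkynylsilane (β-silyl-stabilised cation, loss of one silyl group) gives the silyl ynone; at 0 °C it outpaces reaction of the remote alkene.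

Step 5
Reactants: 8 1-(trimethylsilyl)hept-6-en-1-yn-3-one
Product: 9 (3S)-1-(trimethylsilyl)hept-6-en-1-yn-3-ol
Conditions: RuCl[(S,S)-TsDPEN](p-cymene) (1 mol%), iPrOH, rt
Reagents that add atoms: none
Why: Noyori asymmetric transfer hydrogenation of an alkynyl ketone; the (S,S)-catalyst delivers hydride to the face that gives the (S)-propargylic alcohol (expected ≥97% ee), and the alkene and C–Si bond are inert.

Step 6
Reactants: 9 (3S)-1-(trimethylsilyl)hept-6-en-1-yn-3-ol; 10 methyl acrylate
Product: 12 methyl 4-[(2R,5S)-5-[(trimethylsilyl)ethynyl]oxolan-2-yl]butanoate, via oxolanylmethyl radical 11 (not isolated)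
Conditions: Co(C10H6F3O2)2 [cobalt bis(4,4,4-trifluoro-1-phenylbutane-1,3-dionate)] (10 mol%), 10 (20 equiv), 1,4-cyclohexadiene (10 equiv), air (1 atm), toluene, 60 °C
Reagents that add atoms: none
Why: Proposed new method: an aerobic cobalt-catalysed oxidative cycloetherification/radical conjugate-addition cascade on a secondary propargylic (1-alkynyl) pent-4-en-1-ol; O2 turns the divalent cobalt diketonate into a trivalent cobalt oxidant that binds the hydroxyl of 9 and closes the ring by 5-exo C–O bond formation through a chair-like transition state with the silylalkynyl group pseudo-equatorial, which sets the new C-2 centre trans to the existing one [(2R,5S)]; homolysis of the alkyl–cobalt bond releases the nucleophilic primary radical 11, which adds to the excess electron-poor acrylate, and the resulting electrophilic α-ester radical takes a hydrogen atom from 1,4-cyclohexadiene, which also returns cobalt to the divalent state; the closest known reaction type is the Mukaiyama-type cobalt-catalysed aerobic oxidative cyclisation of 1-alkyl- and 1-aryl-pent-4-en-1-ols to 2,5-trans-tetrahydrofurans with hydroxylative, reductive or alkene-trapping termination, which to my knowledge has not been shown for alkynyl carbinols.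

Step 7
Reactants: 12 methyl 4-[(2R,5S)-5-[(trimethylsilyl)ethynyl]oxolan-2-yl]butanoate; 5 (1Z,9E)-1-bromo-10-iododeca-1,9-diene
Product: 14 methyl 4-[(2R,5S)-5-[(3E,11Z)-12-bromododeca-3,11-dien-1-yn-1-yl]oxolan-2-yl]butanoate, via terminal alkyne 13 (not isolated)
Conditions: K2CO3 (0.2 equiv), MeOH, rt; then 5 (1.1 equiv), Pd(PPh3)4 (5 mol%), CuI (10 mol%), Et3N (3 equiv), THF, degassed, 0 °C to rt
Reagents that add atoms: none
Why: Methanolysis of the C(sp)–Si bond followed by Sonogashira coupling with retention of the E geometry; zerovalent palladium inserts into the C–I bond much faster than into the C–Br bond, so the Z-bromoalkene survives, and no stereocentre is touched.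

**Compound list**
1 | non-8-yn-1-ol | OCCCCCCCC#C | starting material
2 | non-8-ynal | O=CCCCCCCC#C | intermediate
3 | (Z)-1-bromodec-1-en-9-yne | Br/C=C\CCCCCCC#C | intermediate
4 | [(1E,9Z)-10-bromodeca-1,9-dien-1-yl]chlorobis(cyclopentadienyl)zirconium (cyclopentadienyl drawn sigma-bonded) | Br/C=C\CCCCCC/C=C/[Zr](Cl)(C1C=CC=C1)C1C=CC=C1 | intermediate (not isolated)
5 | (1Z,9E)-1-bromo-10-iododeca-1,9-diene | Br/C=C\CCCCCC/C=C/I | intermediate
6 | pent-4-enoyl chloride | C=CCCC(=O)Cl | starting material
7 | bis(trimethylsilyl)acetylene | C[Si](C)(C)C#C[Si](C)(C)C | starting material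
8 | 1-(trimethylsilyl)hept-6-en-1-yn-3-one | C=CCCC(=O)C#C[Si](C)(C)C | intermediate
9 | (3S)-1-(trimethylsilyl)hept-6-en-1-yn-3-ol | C=CCC[C@@H](C#C[Si](C)(C)C)O | intermediate
10 | methyl acrylate | C=CC(=O)OC | starting material
11 | {(2R,5S)-5-[(trimethylsilyl)ethynyl]oxolan-2-yl}methyl radical (trans) | [CH2][C@@H]1CC[C@@H](C#C[Si](C)(C)C)O1 | intermediate (not isolated)
12 | methyl 4-[(2R,5S)-5-[(trimethylsilyl)ethynyl]oxolan-2-yl]butanoate | COC(=O)CCC[C@@H]1CC[C@@H](C#C[Si](C)(C)C)O1 | intermediate
13 | methyl 4-[(2R,5S)-5-ethynyloxolan-2-yl]butanoate | COC(=O)CCC[C@@H]1CC[C@@H](C#C)O1 | intermediate (not isolated)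
14 | methyl 4-[(2R,5S)-5-[(3E,11Z)-12-bromododeca-3,11-dien-1-yn-1-yl]oxolan-2-yl]butanoate (CNP0170116.1) | COC(=O)CCC[C@@H]1CC[C@@H](C#C/C=C/CCCCCC/C=C\Br)O1 | target

**Count**
Total steps: 7. Longest linear sequence: 4 steps (1 → 2 → 3 → 5 → 14, or 6/7 → 8 → 9 → 12 → 14).

**Three steps most likely to fail**

Step 6 (the new cascade). The slim alkynyl group may give a lower trans:cis ratio than alkyl or aryl carbinols. Reductive or O2 trapping of radical 11 may outrun addition to the acrylate. The propargylic α-oxy C–H of the product may autoxidise. The fallback uses known chemistry, sets out from 9 and comes back at 12. Kinetic iodoetherification of 9 (I2, NaHCO3, MeCN, 0 °C) gives trimethyl{[(2S,5S)-5-(iodomethyl)oxolan-2-yl]ethynyl}silane F1 as the major trans isomer (free alcohols typically give only about 2:1 trans:cis), freed from its epimer by chromatography. A tin-mediated Giese addition of F1 to methyl acrylate 10 (Bu3SnH by syringe pump, AIBN, benzene, 80 °C) then gives 12.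

Step 7. Some coupling at the Z-bromoalkene, alkyne homocoupling, or trouble in the one-flask desilylation could erode the yield of the final step. The fallback installs the bromoalkene last; it sets out from 1 and 12 and comes back at 14. Hydrozirconation/iodination of 1 (Cp2Zr(H)Cl, 2.2 equiv, then I2) gives (E)-9-iodonon-8-en-1-ol F2. Desilylation of 12 and Sonogashira coupling with F2 under the step 7 conditions gives methyl 4-[(2R,5S)-5-[(3E)-11-hydroxyundec-3-en-1-yn-1-yl]oxolan-2-yl]butanoate F3. Dess–Martin oxidation gives methyl 4-[(2R,5S)-5-[(3E)-11-oxoundec-3-en-1-yn-1-yl]oxolan-2-yl]butanoate F4. The bromomethylene Wittig reaction of step 2, applied to F4 at −78 °C, gives 14.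

Step 2. The E-bromoalkene formed alongside the Z isomer is hard to remove later, and excess base can dehydrobrominate the product. The fallback builds the Z-bromoalkene by syn reduction of a bromoalkyne; it sets out from 1 and comes back at 3. NBS with catalytic AgNO3 in acetone gives 9-bromonon-8-yn-1-ol F5. Hydroboration with dicyclohexylborane (2.2 equiv, THF, 0 °C) followed by protonolysis with AcOH gives (Z)-9-bromonon-8-en-1-ol F6 (syn B–H addition, retention on protonolysis). TEMPO/PhI(OAc)2 oxidation gives (Z)-9-bromonon-8-enal F7. Seyferth–Gilbert homologation with dimethyl (1-diazo-2-oxopropyl)phosphonate, K2CO3, MeOH gives 3.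

**Further compounds**
F1 | step 6 | trimethyl{[(2S,5S)-5-(iodomethyl)oxolan-2-yl]ethynyl}silane | IC[C@@H]1CC[C@@H](C#C[Si](C)(C)C)O1
F2 | step 7 | (E)-9-iodonon-8-en-1-ol | OCCCCCCC/C=C/I
F3 | step 7 | methyl 4-[(2R,5S)-5-[(3E)-11-hydroxyundec-3-en-1-yn-1-yl]oxolan-2-yl]butanoate | COC(=O)CCC[C@@H]1CC[C@@H](C#C/C=C/CCCCCCCO)O1
F4 | step 7 | methyl 4-[(2R,5S)-5-[(3E)-11-oxoundec-3-en-1-yn-1-yl]oxolan-2-yl]butanoate | COC(=O)CCC[C@@H]1CC[C@@H](C#C/C=C/CCCCCCC=O)O1
F5 | step 2 | 9-bromonon-8-yn-1-ol | OCCCCCCCC#CBr
F6 | step 2 | (Z)-9-bromonon-8-en-1-ol | OCCCCCCC/C=C\Br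
F7 | step 2 | (Z)-9-bromonon-8-enal | O=CCCCCCC/C=C\Br
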